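**Retrosynthetic overview**
1. Labels: ring C1 (stereocentre), C2, C3=C4(CH2OH), C5, C6, C7=C8(Me), C9, C10, C11=C12(Me), C13, C14; side chain C15(Me)=C16–C17–C18=C19Me2. The only ring (14-membered) is closed late at C9–C10 by intramolecular alkylation of an allyl sulfone carbanion with an allylic bromide; Pd/hydride desulfonylation and desilylation finish.
2. The open chain comes from a Z-selective Ando olefination (C3=C4, ester later reduced to CH2OH) of an aldehyde fragment (C1–C3, C10–C19) with a phosphonate fragment (C4–C9).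
3. C1 and the E side-chain alkene come from a Johnson–Claisen rearrangement of an (R) allylic alcohol (1,3-chirality transfer).
4. That alcohol is made by the key C–C bond formation: intermolecular Brown asymmetric carbonyl allylation joining an allyl fragment to a nerol-derived (2E,6Z)-enal, then cross-metathesis to the prenyl end.
5. Nerol supplies the Z alkene (C11=C12); 5-bromo-2-methylpent-2-ene supplies the E alkene (C7=C8).

Assumption: ethyl 2-[bis(2-methylphenoxy)phosphoryl]acetate, (+)-Ipc2BOMe and 5-bromo-2-methylpent-2-ene are bought; the target SMILES is read as (R) at C1.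

**Route**

Step 1
Reactants: 1 nerol
Product: 2 neryl bromide, (2Z)-1-bromo-3,7-dimethylocta-2,6-diene
Conditions: PBr3 (0.4 equiv), pyridine (cat.), Et2O, −10 °C
Reagents that add atoms: phosphorus tribromide, BrP(Br)Br
Why: Bromination of the primary allylic alcohol through its phosphite ester (SN2) at low temperature gives the bromide without allylic transposition, so the Z geometry bought with nerol is kept.

Step 2
Reactants: 2 neryl bromide
Product: 3 neryl phenyl sulfone, {[(2Z)-3,7-dimethylocta-2,6-dien-1-yl]sulfonyl}benzene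
Conditions: PhSO2Na (1.3 equiv), DMF, rt
Reagents that add atoms: sodium benzenesulfinate, [Na+].[O-]S(=O)c1ccccc1
Why: S-alkylation of the sulfinate by the primary allylic bromide (SN2) installs the sulfone that later stabilizes the ring-closing carbanion.

Step 3
Reactants: 3 neryl phenyl sulfone
Product: 4 (2E,6Z)-2,6-dimethyl-8-(phenylsulfonyl)octa-2,6-dien-1-ol
Conditions: SeO2 (0.3 equiv), t-BuOOH (3 equiv), salicylic acid (0.1 equiv), CH2Cl2, rt
Reagents that add atoms: tert-butyl hydroperoxide, CC(C)(C)OO (oxygen passed on through SeO2, O=[Se]=O)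
Why: Riley allylic oxidation (ene reaction then [2,3]-sigmatropic shift) attacks the electron-richer distal alkene and oxidizes only its E methyl group, so the new allylic alcohol is E and the sulfone-deactivated Z alkene is untouched.

Step 4
Reactants: 4 (2E,6Z)-2,6-dimethyl-8-(phenylsulfonyl)octa-2,6-dien-1-ol
Product: 5 (2E,6Z)-2,6-dimethyl-8-(phenylsulfonyl)octa-2,6-dienal
Conditions: MnO2 (15 equiv), CH2Cl2, rt
Reagents that add atoms: none
Why: MnO2 oxidizes the allylic alcohol selectively to the enal without isomerizing either alkene.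

Step 5
Reactants: 5 (2E,6Z)-2,6-dimethyl-8-(phenylsulfonyl)octa-2,6-dienal; 6 allylmagnesium bromide
Product: 9 (4R,5E,9Z)-5,9-dimethyl-11-(phenylsulfonyl)undeca-1,5,9-trien-4-ol, via (+)-B-allyldiisopinocampheylborane 7 (not isolated), via diisopinocampheylborinate ester 8 (not isolated)
Conditions: (+)-Ipc2BOMe (from (−)-α-pinene), 6, Et2O, −78 °C → rt; then 5, −78 °C; then 3 M NaOH, 30% H2O2, 0 °C → rt
Reagents that add atoms: none
Why: Brown asymmetric allylboration (carbonyl allylation) joins the allyl fragment to the enal through a chair six-membered transition state in which the isopinocampheyl groups of this borane antipode direct allyl to the Re face, setting the (R) carbinol centre.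

Step 6
Reactants: 9 (4R,5E,9Z)-5,9-dimethyl-11-(phenylsulfonyl)undeca-1,5,9-trien-4-ol
Product: 10 (5R,6E,10Z)-2,6,10-trimethyl-12-(phenylsulfonyl)dodeca-2,6,10-trien-5-ol
Conditions: 2-methylbut-2-ene (neat, large excess), second-generation Grubbs catalyst RuCl2(=CHPh)(PCy3)(H2IMes) (5 mol%), 35 °C
Reagents that add atoms: 2-methylbut-2-ene, CC=C(C)C
Why: Olefin cross-metathesis exchanges the terminal CH2 of the only monosubstituted alkene for C(CH3)2 (prenyl end), the trisubstituted alkenes being too hindered to react.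

Step 7
Reactants: 10 (5R,6E,10Z)-2,6,10-trimethyl-12-(phenylsulfonyl)dodeca-2,6,10-trien-5-ol
Product: 12 ethyl (3R,4E)-4,8-dimethyl-3-[(3Z)-3-methyl-5-(phenylsulfonyl)pent-3-en-1-yl]nona-4,7-dienoate, via mixed ketene acetal 11 (not isolated)
Conditions: CH3C(OEt)3 (6 equiv), EtCO2H (0.1 equiv), xylene, 135 °C, EtOH distilled off
Reagents that add atoms: triethyl orthoacetate, CCOC(C)(OCC)OCC
Why: Johnson orthoester Claisen rearrangement: the [3,3] shift through a chair with the carbinol substituent equatorial gives the E trisubstituted alkene and transfers the (R) carbinol chirality suprafacially to C1, which becomes (R).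

Step 8
Reactants: 12 ethyl (3R,4E)-4,8-dimethyl-3-[(3Z)-3-methyl-5-(phenylsulfonyl)pent-3-en-1-yl]nona-4,7-dienoate
Product: 13 (3R,4E)-4,8-dimethyl-3-[(3Z)-3-methyl-5-(phenylsulfonyl)pent-3-en-1-yl]nona-4,7-dien-1-ol
Conditions: i-Bu2AlH (2.5 equiv), CH2Cl2, −78 → 0 °C; aq. KNaC4H4O6 work-up
Reagents that add atoms: none
Why: Hydride reduction of the ester to the primary alcohol leaves sulfone and alkenes alone, and C1 is not alpha to the carbonyl so it cannot epimerize.

Step 9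
Reactants: 13 (3R,4E)-4,8-dimethyl-3-[(3Z)-3-methyl-5-(phenylsulfonyl)pent-3-en-1-yl]nona-4,7-dien-1-ol
Product: 14 (3R,4E)-4,8-dimethyl-3-[(3Z)-3-methyl-5-(phenylsulfonyl)pent-3-en-1-yl]nona-4,7-dienal
Conditions: Dess–Martin periodinane (1.3 equiv), CH2Cl2, 0 °C → rt
Reagents that add atoms: none
Why: Dess–Martin oxidation gives the aldehyde under non-basic conditions, so the beta stereocentre and the allyl sulfone are not disturbed.

Step 10
Reactants: 15 5-bromo-2-methylpent-2-ene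
Product: 16 (2E)-5-bromo-2-methylpent-2-en-1-ol
Conditions: SeO2 (0.3 equiv), t-BuOOH (3 equiv), salicylic acid (0.1 equiv), CH2Cl2, rt
Reagents that add atoms: tert-butyl hydroperoxide, CC(C)(C)OO (oxygen passed on through SeO2, O=[Se]=O)
Why: Riley allylic oxidation hydroxylates only the E methyl of the gem-dimethyl alkene, fixing the E geometry of the future C7=C8 bond.

Step 11
Reactants: 16 (2E)-5-bromo-2-methylpent-2-en-1-ol
Product: 17 {[(2E)-5-bromo-2-methylpent-2-en-1-yl]oxy}(tert-butyl)dimethylsilane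
Conditions: TBSCl, imidazole, CH2Cl2, 0 °C → rt
Reagents that add atoms: tert-butyldimethylsilyl chloride, CC(C)(C)[Si](C)(C)Cl
Why: Silylation protects the allylic alcohol as a TBS ether that survives the basic steps and is later removable beside a TBDPS ether.

Step 12
Reactants: 17 {[(2E)-5-bromo-2-methylpent-2-en-1-yl]oxy}(tert-butyl)dimethylsilane
Product: 18 tert-butyl{[(2E)-5-iodo-2-methylpent-2-en-1-yl]oxy}dimethylsilane
Conditions: NaI (3 equiv), acetone, reflux
Reagents that add atoms: sodium iodide, [Na+].[I-]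
Why: Finkelstein halide exchange (SN2) gives the more reactive primary iodide for the next alkylation.

Step 13
Reactants: 19 ethyl 2-[bis(2-methylphenoxy)phosphoryl]acetate; 18 tert-butyl{[(2E)-5-iodo-2-methylpent-2-en-1-yl]oxy}dimethylsilane
Product: 21 ethyl (5E)-2-[bis(2-methylphenoxy)phosphoryl]-7-{[tert-butyl(dimethyl)silyl]oxy}-6-methylhept-5-enoate (racemic at C2), via sodium phosphonoacetate carbanion 20 (not isolated)
Conditions: NaH (1.0 equiv), DMSO, rt; then 18, rt → 50 °C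
Reagents that add atoms: none
Why: SN2 C-alkylation of the stabilized phosphonoacetate carbanion by the primary iodide puts the C5–C9 chain on the olefination reagent.

Step 14
Reactants: 21 ethyl (5E)-2-[bis(2-methylphenoxy)phosphoryl]-7-{[tert-butyl(dimethyl)silyl]oxy}-6-methylhept-5-enoate; 14 (3R,4E)-4,8-dimethyl-3-[(3Z)-3-methyl-5-(phenylsulfonyl)pent-3-en-1-yl]nona-4,7-dienal
Product: 23 ethyl (2Z,5R,6E)-2-[(3E)-5-{[tert-butyl(dimethyl)silyl]oxy}-4-methylpent-3-en-1-yl]-6,10-dimethyl-5-[(3Z)-3-methyl-5-(phenylsulfonyl)pent-3-en-1-yl]undeca-2,6,9-trienoate, via sodium phosphonate carbanion 22 (not isolated)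
Conditions: NaH (1.0 equiv), THF, 0 °C; then 14, −78 → 0 °C
Reagents that add atoms: none
Why: Ando Z-selective Horner–Wadsworth–Emmons olefination: the electron-poor diaryl phosphonate eliminates fast from the first-formed adduct, so the aldehyde chain (C2) ends up cis to the ester, which is the C3=C4 geometry of the target.

Step 15
Reactants: 23 ethyl (2Z,5R,6E)-trienoate from step 14
Product: 24 (2Z,5R,6E)-2-[(3E)-5-{[tert-butyl(dimethyl)silyl]oxy}-4-methylpent-3-en-1-yl]-6,10-dimethyl-5-[(3Z)-3-methyl-5-(phenylsulfonyl)pent-3-en-1-yl]undeca-2,6,9-trien-1-ol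
Conditions: i-Bu2AlH (2.5 equiv), CH2Cl2, −78 °C; aq. KNaC4H4O6 work-up
Reagents that add atoms: none
Why: 1,2-Reduction of the unsaturated ester by i-Bu2AlH gives the allylic alcohol (the future CH2OH) with the alkene geometry unchanged.

Step 16
Reactants: 24 allylic alcohol from step 15
Product: 25 tert-butyl{[(2Z,5R,6E)-2-[(3E)-5-{[tert-butyl(dimethyl)silyl]oxy}-4-methylpent-3-en-1-yl]-6,10-dimethyl-5-[(3Z)-3-methyl-5-(phenylsulfonyl)pent-3-en-1-yl]undeca-2,6,9-trien-1-yl]oxy}diphenylsilane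
Conditions: TBDPSCl, imidazole, DMF, rt
Reagents that add atoms: tert-butyldiphenylsilyl chloride, CC(C)(C)[Si](Cl)(c1ccccc1)c1ccccc1
Why: Silylation masks the future CH2OH as a robust TBDPS ether so that no alkoxide or ester is present during the base-mediated ring closure.

Step 17
Reactants: 25 bis-silyl ether from step 16
Product: 26 (2E,6Z,9R,10E)-6-({[tert-butyl(diphenyl)silyl]oxy}methyl)-2,10,14-trimethyl-9-[(3Z)-3-methyl-5-(phenylsulfonyl)pent-3-en-1-yl]pentadeca-2,6,10,13-tetraen-1-ol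
Conditions: PPTS (0.2 equiv), MeOH, rt
Reagents that add atoms: none
Why: Acid-catalysed methanolysis cleaves the primary TBS ether far faster than the bulkier TBDPS ether, freeing only the C9 hydroxyl.

Step 18
Reactants: 26 C9 alcohol from step 17
Product: 27 tert-butyl{[(2Z,5R,6E)-2-[(3E)-5-bromo-4-methylpent-3-en-1-yl]-6,10-dimethyl-5-[(3Z)-3-methyl-5-(phenylsulfonyl)pent-3-en-1-yl]undeca-2,6,9-trien-1-yl]oxy}diphenylsilane
Conditions: CBr4 (1.3 equiv), PPh3 (1.4 equiv), CH2Cl2, 0 °C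
Reagents that add atoms: carbon tetrabromide, BrC(Br)(Br)Br
Why: Appel reaction converts the primary allylic alcohol to the bromide by SN2 on the alkoxyphosphonium ion, without allylic shift or E/Z change.

Step 19
Reactants: 27 bromo sulfone from step 18
Product: 29 tert-butyl{[(1Z,4E,8Z,12R)-5,9-dimethyl-12-[(2E)-6-methylhepta-2,5-dien-2-yl]-7-(phenylsulfonyl)cyclotetradeca-1(14),4,8-trien-1-yl]methoxy}diphenylsilane (both epimers at the sulfone carbon), via potassium sulfonyl carbanion 28 (not isolated)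
Conditions: KN(SiMe3)2 (1.3 equiv), THF, −20 °C, 27 added over 8 h to 0.002 M; aq. NH4Cl
Reagents that add atoms: none
Why: Intramolecular SN2 alkylation of the allyl sulfone carbanion by the primary allylic bromide under pseudo-high dilution closes the 14-membered ring at C9–C10; the new sulfone-bearing centre is an epimer mixture that is erased in the next step.

Step 20
Reactants: 29 macrocyclic sulfone from step 19
Product: 30 tert-butyl{[(1Z,4E,8Z,12R)-5,9-dimethyl-12-[(2E)-6-methylhepta-2,5-dien-2-yl]cyclotetradeca-1(14),4,8-trien-1-yl]methoxy}diphenylsilane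
Conditions: PdCl2(dppp) (10 mol%), LiBHEt3 (2.5 equiv), THF, 0 °C
Reagents that add atoms: none
Why: Palladium-catalysed reductive desulfonylation: zerovalent palladium ionizes the allylic sulfone to a π-allyl complex and hydride goes to the less substituted terminus (C10), which keeps the C11=C12 alkene in place and, since syn/anti exchange at the fully substituted terminus is slow, keeps it Z.

Step 21
Reactants: 30 macrocyclic silyl ether from step 20
Product: 31 [(1Z,4E,8Z,12R)-5,9-dimethyl-12-[(2E)-6-methylhepta-2,5-dien-2-yl]cyclotetradeca-1(14),4,8-trien-1-yl]methanol (target)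
Conditions: Bu4NF (1.5 equiv), THF, 0 °C → rt
Reagents that add atoms: none
Why: Fluoride-mediated desilylation frees the primary allylic alcohol without touching the skipped diene or the ring alkenes.

**Compound list**
1 | nerol, (2Z)-3,7-dimethylocta-2,6-dien-1-ol | CC(C)=CCC/C(C)=C\CO | starting material
2 | neryl bromide | CC(C)=CCC/C(C)=C\CBr | intermediate
3 | neryl phenyl sulfone | CC(C)=CCC/C(C)=C\CS(=O)(=O)c1ccccc1 | intermediate
4 | (2E,6Z)-2,6-dimethyl-8-(phenylsulfonyl)octa-2,6-dien-1-ol | OC/C(C)=C/CC/C(C)=C\CS(=O)(=O)c1ccccc1 | intermediate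
5 | (2E,6Z)-2,6-dimethyl-8-(phenylsulfonyl)octa-2,6-dienal | O=C/C(C)=C/CC/C(C)=C\CS(=O)(=O)c1ccccc1 | intermediate
6 | allylmagnesium bromide | C=CC[Mg]Br | starting material
7 | (+)-B-allyldiisopinocampheylborane (not isolated) | C=CCB([C@H]1C[C@H]2C[C@@H]([C@@H]1C)C2(C)C)[C@H]1C[C@H]2C[C@@H]([C@@H]1C)C2(C)C | intermediate
8 | (4R,5E,9Z)-5,9-dimethyl-11-(phenylsulfonyl)undeca-1,5,9-trien-4-yl diisopinocampheylborinate (not isolated) | C=CC[C@@H](OB([C@H]1C[C@H]2C[C@@H]([C@@H]1C)C2(C)C)[C@H]1C[C@H]2C[C@@H]([C@@H]1C)C2(C)C)/C(C)=C/CC/C(C)=C\CS(=O)(=O)c1ccccc1 | intermediate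
9 | (4R,5E,9Z)-5,9-dimethyl-11-(phenylsulfonyl)undeca-1,5,9-trien-4-ol | C=CC[C@@H](O)/C(C)=C/CC/C(C)=C\CS(=O)(=O)c1ccccc1 | intermediate
10 | (5R,6E,10Z)-2,6,10-trimethyl-12-(phenylsulfonyl)dodeca-2,6,10-trien-5-ol | CC(C)=CC[C@@H](O)/C(C)=C/CC/C(C)=C\CS(=O)(=O)c1ccccc1 | intermediate
11 | (5R,6E,10Z)-5-[(1-ethoxyethenyl)oxy]-2,6,10-trimethyl-12-(phenylsulfonyl)dodeca-2,6,10-triene (not isolated) | CC(C)=CC[C@@H](OC(=C)OCC)/C(C)=C/CC/C(C)=C\CS(=O)(=O)c1ccccc1 | intermediate
12 | ethyl (3R,4E)-4,8-dimethyl-3-[(3Z)-3-methyl-5-(phenylsulfonyl)pent-3-en-1-yl]nona-4,7-dienoate | CCOC(=O)C[C@@H](CC/C(C)=C\CS(=O)(=O)c1ccccc1)/C(C)=C/CC=C(C)C | intermediate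
13 | (3R,4E)-4,8-dimethyl-3-[(3Z)-3-methyl-5-(phenylsulfonyl)pent-3-en-1-yl]nona-4,7-dien-1-ol | OCC[C@@H](CC/C(C)=C\CS(=O)(=O)c1ccccc1)/C(C)=C/CC=C(C)C | intermediate
14 | (3R,4E)-4,8-dimethyl-3-[(3Z)-3-methyl-5-(phenylsulfonyl)pent-3-en-1-yl]nona-4,7-dienal | O=CC[C@@H](CC/C(C)=C\CS(=O)(=O)c1ccccc1)/C(C)=C/CC=C(C)C | intermediate
15 | 5-bromo-2-methylpent-2-ene | CC(C)=CCCBr | starting material
16 | (2E)-5-bromo-2-methylpent-2-en-1-ol | OC/C(C)=C/CCBr | intermediate
17 | {[(2E)-5-bromo-2-methylpent-2-en-1-yl]oxy}(tert-butyl)dimethylsilane | CC(C)(C)[Si](C)(C)OC/C(C)=C/CCBr | intermediate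
18 | tert-butyl{[(2E)-5-iodo-2-methylpent-2-en-1-yl]oxy}dimethylsilane | CC(C)(C)[Si](C)(C)OC/C(C)=C/CCI | intermediate
19 | ethyl 2-[bis(2-methylphenoxy)phosphoryl]acetate | CCOC(=O)CP(=O)(Oc1ccccc1C)Oc1ccccc1C | starting material
20 | sodium salt of the carbanion of 19 (not isolated) | [Na+].CCOC(=O)[CH-]P(=O)(Oc1ccccc1C)Oc1ccccc1C | intermediate
21 | ethyl (5E)-2-[bis(2-methylphenoxy)phosphoryl]-7-{[tert-butyl(dimethyl)silyl]oxy}-6-methylhept-5-enoate (racemic at C2) | CCOC(=O)C(CC/C=C(\C)CO[Si](C)(C)C(C)(C)C)P(=O)(Oc1ccccc1C)Oc1ccccc1C | intermediate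
22 | sodium salt of the carbanion of 21 (not isolated) | [Na+].CCOC(=O)[C-](CC/C=C(\C)CO[Si](C)(C)C(C)(C)C)P(=O)(Oc1ccccc1C)Oc1ccccc1C | intermediate
23 | ethyl (2Z,5R,6E)-2-[(3E)-5-{[tert-butyl(dimethyl)silyl]oxy}-4-methylpent-3-en-1-yl]-6,10-dimethyl-5-[(3Z)-3-methyl-5-(phenylsulfonyl)pent-3-en-1-yl]undeca-2,6,9-trienoate | CCOC(=O)/C(CC/C=C(\C)CO[Si](C)(C)C(C)(C)C)=C\C[C@@H](CC/C(C)=C\CS(=O)(=O)c1ccccc1)/C(C)=C/CC=C(C)C | intermediate
24 | (2Z,5R,6E)-2-[(3E)-5-{[tert-butyl(dimethyl)silyl]oxy}-4-methylpent-3-en-1-yl]-6,10-dimethyl-5-[(3Z)-3-methyl-5-(phenylsulfonyl)pent-3-en-1-yl]undeca-2,6,9-trien-1-ol | OC/C(CC/C=C(\C)CO[Si](C)(C)C(C)(C)C)=C\C[C@@H](CC/C(C)=C\CS(=O)(=O)c1ccccc1)/C(C)=C/CC=C(C)C | intermediate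
25 | TBDPS ether of 24 (name as in step 16) | CC(C)(C)[Si](c1ccccc1)(c1ccccc1)OC/C(CC/C=C(\C)CO[Si](C)(C)C(C)(C)C)=C\C[C@@H](CC/C(C)=C\CS(=O)(=O)c1ccccc1)/C(C)=C/CC=C(C)C | intermediate
26 | (2E,6Z,9R,10E)-6-({[tert-butyl(diphenyl)silyl]oxy}methyl)-2,10,14-trimethyl-9-[(3Z)-3-methyl-5-(phenylsulfonyl)pent-3-en-1-yl]pentadeca-2,6,10,13-tetraen-1-ol | CC(C)(C)[Si](c1ccccc1)(c1ccccc1)OC/C(CC/C=C(\C)CO)=C\C[C@@H](CC/C(C)=C\CS(=O)(=O)c1ccccc1)/C(C)=C/CC=C(C)C | intermediate
27 | allylic bromide of 26 (name as in step 18) | CC(C)(C)[Si](c1ccccc1)(c1ccccc1)OC/C(CC/C=C(\C)CBr)=C\C[C@@H](CC/C(C)=C\CS(=O)(=O)c1ccccc1)/C(C)=C/CC=C(C)C | intermediate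
28 | potassium salt of the sulfonyl carbanion of 27 (not isolated) | [K+].CC(C)(C)[Si](c1ccccc1)(c1ccccc1)OC/C(CC/C=C(\C)CBr)=C\C[C@@H](CC/C(C)=C\[CH-]S(=O)(=O)c1ccccc1)/C(C)=C/CC=C(C)C | intermediate
29 | macrocyclic sulfone (name as in step 19; both epimers at the sulfone carbon) | CC(C)=CC/C=C(\C)[C@H]1C/C=C(\CO[Si](c2ccccc2)(c2ccccc2)C(C)(C)C)CC/C=C(\C)CC(S(=O)(=O)c2ccccc2)/C=C(/C)CC1 | intermediate
30 | TBDPS ether of the target (name as in step 20) | CC(C)=CC/C=C(\C)[C@H]1C/C=C(\CO[Si](c2ccccc2)(c2ccccc2)C(C)(C)C)CC/C=C(\C)CC/C=C(/C)CC1 | intermediate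
31 | [(1Z,4E,8Z,12R)-5,9-dimethyl-12-[(2E)-6-methylhepta-2,5-dien-2-yl]cyclotetradeca-1(14),4,8-trien-1-yl]methanol | CC(C)=CC/C=C(\C)[C@H]1C/C=C(\CO)CC/C=C(\C)CC/C=C(/C)CC1 | target

**Totals**
Total steps: 21. Longest linear sequence: 17 steps (steps 1–9, then 14–21).

**Three steps most likely to fail, each with a fallback**

Step 3 (SeO2 oxidation of 3: moderate conversion, over-oxidation, some attack at other allylic positions). The fallback replaces C–H oxidation by alkene cleavage and re-olefination; it sets out from 3 and comes back at 5. mCPBA (1.0 equiv, CH2Cl2, 0 °C) epoxidizes only the electron-richer distal alkene and gives racemic 2,2-dimethyl-3-[(3Z)-3-methyl-5-(phenylsulfonyl)pent-3-en-1-yl]oxirane F1. H5IO6 in THF/Et2O at 0 °C cleaves the epoxide to (4Z)-4-methyl-6-(phenylsulfonyl)hex-4-enal F2 with loss of acetone. A Wittig reaction of this aldehyde with the stabilized ylide Ph3P=C(CH3)CHO (toluene, 90 °C) is E-selective and gives enal 5 directly, so 4 is bypassed.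

Step 14 (Z selectivity and rate of the olefination with the alpha-branched phosphonate 21, and behind it the alkylation that makes 21). The fallback fixes the geometry with a small bromophosphonate and brings in the C5–C9 chain by stereoretentive cross-coupling; it sets out from 14 and 18 and comes back at 24. Aldehyde 14 and methyl 2-bromo-2-[bis(2,2,2-trifluoroethoxy)phosphoryl]acetate (t-BuOK, 18-crown-6, THF, −78 °C) give methyl (2E,5R,6E)-2-bromo-6,10-dimethyl-5-[(3Z)-3-methyl-5-(phenylsulfonyl)pent-3-en-1-yl]undeca-2,6,9-trienoate F3, in which the ester is cis to the chain. Iodide 18 with Zn dust and LiCl in THF at 40 °C gives [(3E)-5-{[tert-butyl(dimethyl)silyl]oxy}-4-methylpent-3-en-1-yl]zinc iodide F4. Negishi coupling of the two (PdCl2(dppf), THF, 50 °C) proceeds with retention and gives methyl (2Z,5R,6E)-2-[(3E)-5-{[tert-butyl(dimethyl)silyl]oxy}-4-methylpent-3-en-1-yl]-6,10-dimethyl-5-[(3Z)-3-methyl-5-(phenylsulfonyl)pent-3-en-1-yl]undeca-2,6,9-trienoate F5, which i-Bu2AlH reduces to 24.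

Step 19 (macrocyclization: oligomerization or elimination with the strongly basic mono-stabilized carbanion). The fallback uses a doubly activated, weakly basic nucleophile that cyclizes under carbonate conditions; it sets out from 25 and comes back at 29. Deprotonation of 25 (n-BuLi, 2.1 equiv, THF, −78 °C) and acylation with ClCO2Me give the methyl alpha-(phenylsulfonyl) ester of 25 (CO2CH3 on C10) F6. PPTS in MeOH removes the TBS group to give the C9 alcohol of that sulfonyl ester F7, and CBr4/PPh3 gives the corresponding C9 allylic bromide F8. Slow addition to Cs2CO3 in DMF at 60 °C (0.003 M) closes the ring to the 14-membered sulfonyl ester with quaternary C10 F9. Me4NOAc in DMSO at 100 °C removes the methoxycarbonyl group and returns 29.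

**Further compounds**
F1 | step 3 | 2,2-dimethyl-3-[(3Z)-3-methyl-5-(phenylsulfonyl)pent-3-en-1-yl]oxirane (racemic) | CC1(C)OC1CC/C(C)=C\CS(=O)(=O)c1ccccc1
F2 | step 3 | (4Z)-4-methyl-6-(phenylsulfonyl)hex-4-enal | O=CCC/C(C)=C\CS(=O)(=O)c1ccccc1
F3 | step 14 | methyl (2E,5R,6E)-2-bromo-6,10-dimethyl-5-[(3Z)-3-methyl-5-(phenylsulfonyl)pent-3-en-1-yl]undeca-2,6,9-trienoate | COC(=O)/C(Br)=C\C[C@@H](CC/C(C)=C\CS(=O)(=O)c1ccccc1)/C(C)=C/CC=C(C)C
F4 | step 14 | [(3E)-5-{[tert-butyl(dimethyl)silyl]oxy}-4-methylpent-3-en-1-yl]zinc iodide | CC(C)(C)[Si](C)(C)OC/C(C)=C/CC[Zn]I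
F5 | step 14 | methyl (2Z,5R,6E)-2-[(3E)-5-{[tert-butyl(dimethyl)silyl]oxy}-4-methylpent-3-en-1-yl]-6,10-dimethyl-5-[(3Z)-3-methyl-5-(phenylsulfonyl)pent-3-en-1-yl]undeca-2,6,9-trienoate | COC(=O)/C(CC/C=C(\C)CO[Si](C)(C)C(C)(C)C)=C\C[C@@H](CC/C(C)=C\CS(=O)(=O)c1ccccc1)/C(C)=C/CC=C(C)C
F6 | step 19 | methyl alpha-(phenylsulfonyl) ester of 25 (CO2CH3 on C10; both epimers) | CC(C)(C)[Si](c1ccccc1)(c1ccccc1)OC/C(CC/C=C(\C)CO[Si](C)(C)C(C)(C)C)=C\C[C@@H](CC/C(C)=C\C(C(=O)OC)S(=O)(=O)c1ccccc1)/C(C)=C/CC=C(C)C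
F7 | step 19 | C9 alcohol of that sulfonyl ester | CC(C)(C)[Si](c1ccccc1)(c1ccccc1)OC/C(CC/C=C(\C)CO)=C\C[C@@H](CC/C(C)=C\C(C(=O)OC)S(=O)(=O)c1ccccc1)/C(C)=C/CC=C(C)C
F8 | step 19 | C9 allylic bromide of that sulfonyl ester | CC(C)(C)[Si](c1ccccc1)(c1ccccc1)OC/C(CC/C=C(\C)CBr)=C\C[C@@H](CC/C(C)=C\C(C(=O)OC)S(=O)(=O)c1ccccc1)/C(C)=C/CC=C(C)C
F9 | step 19 | 14-membered sulfonyl ester with quaternary C10 (29 carrying CO2CH3 on the sulfone carbon; both epimers) | CC(C)=CC/C=C(\C)[C@H]1C/C=C(\CO[Si](c2ccccc2)(c2ccccc2)C(C)(C)C)CC/C=C(\C)CC(C(=O)OC)(S(=O)(=O)c2ccccc2)/C=C(/C)CC1
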